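Atom labels below use aromadendrane numbering: C1 and C5 are the ring-fusion CH, C2 the acetal CH, C3 the enol-ether CH, C4 the carbon bearing C15H2OAc, C6/C7 the cyclopropane CH, C10 the spiro carbon, C14 the epoxide CH2.

Assumption: racemic glycidyl acetate is used because its stereocentre becomes sp2 C4 in the target. Compounds 8–11 are therefore inconsequential C4-epimer mixtures.

## Retrosynthetic overview

1. The dihydropyran acetal is made last, by self-closure and acetylation of a C2/C3 1,5-dialdehyde that comes from oxidation of a 1,5-diol.
2. The spiro-epoxide comes from OH-directed epoxidation of a C10 exocyclic methylene, which comes from the C10 ketone.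
3. Key disconnection, C4–C5: the β-titanoxy radical from glycidyl acetate adds to the cyclopropyl-bearing β-carbon of a 2-(hydroxymethyl)enone. The spin lands on C1 and is never cyclopropylcarbinyl. This step sets C5 and C1.
4. The enone comes from Baylis–Hillman hydroxymethylation, allylic oxidation, and enantioselective dimethylcyclopropanation of 1,3-cycloheptadiene.
5. Ring order: seven-membered ring (purchased), then cyclopropane, then epoxide, then dihydropyran.

## Route

**Step 1**
Reactants: 1, cyclohepta-1,3-diene (1.5 equiv); 2, 2,2-dichloropropane
Product: 3, (1R,7S)-8,8-dimethylbicyclo[5.1.0]oct-2-ene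
Conditions: chiral (oxazoline–iminopyridine)CoBr2 (10 mol %, the ligand enantiomer that gives 1R,7S), Zn, ZnBr2, THF, 23 °C
Reagents that add atoms: none (the CMe2 unit comes from 2)
Why: In this cobalt-catalysed reductive Simmons–Smith-type dimethylcyclopropanation, 1,3-dienes are the preferred substrates and stop at the vinylcyclopropane, syn transfer gives the cis fusion, and the chiral ligand selects one of the two enantiotopic alkene faces, fixing C6 and C7.

**Step 2**
Reactants: 3
Product: 4, (1R,7S)-8,8-dimethylbicyclo[5.1.0]oct-2-en-4-one
Conditions: CrO3, 3,5-dimethylpyrazole, CH2Cl2, −20 °C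
Reagents that add atoms: chromium trioxide, O=[Cr](=O)=O
Why: This Cr(VI)–dimethylpyrazole allylic oxidation can only attack C4H2, because the other allylic position is a strong cyclopropyl C–H, and it follows the carene-to-carenone type of oxidation without touching a stereocentre.

**Step 3**
Reactants: 4; 5, formaldehyde (37 % aq.)
Product: 6, (1R,7S)-3-(hydroxymethyl)-8,8-dimethylbicyclo[5.1.0]oct-2-en-4-one
Conditions: DMAP (0.3 equiv; n-Bu3P as alternative), THF–H2O, rt
Reagents that add atoms: none
Why: This Morita–Baylis–Hillman α-hydroxymethylation of a cyclic enone installs C2 before the key step, so that C1 is later defined by delivery of H rather than of carbon, and it creates no new stereocentre.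

**Step 4 (key step)**
Reactants: 6; 7, (±)-oxiran-2-ylmethyl acetate (glycidyl acetate, 3 equiv, added over 6 h)
Product: 8, 3-hydroxy-2-[(1R,2S,3S,7S)-3-(hydroxymethyl)-8,8-dimethyl-4-oxobicyclo[5.1.0]octan-2-yl]propyl acetate. The two new ring substituents are cis to each other and anti to the CMe2 bridge.
Conditions: Cp2TiCl2 (20 mol %), Mn, 2,4,6-collidine·HCl, THF, rt
Reagents that add atoms: none (only 2 H, from collidinium)
Why: In this Nugent–RajanBabu reductive epoxide opening and Giese addition, Cp2TiCl gives the secondary radical •CH(CH2OTi)(CH2OAc), which attacks C5 anti to the endo-methyl of the cyclopropane (sets C5) and places the spin on C1 as an α-keto radical with no cyclopropane or C–O clock; a second Ti(III) forms the enolate, which is C-protonated in situ anti to the bulky new C5 substituent to give the contra-thermodynamic 1,5-cis product (sets C1), with the C3-OH and C15-OAc arms differentiated without protecting groups.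

**Step 5**
Reactants: 8
Product: 9, 3-hydroxy-2-[(1R,2R,3R,7S)-3-(hydroxymethyl)-8,8-dimethyl-4-methylidenebicyclo[5.1.0]octan-2-yl]propyl acetate. The geometry is unchanged; the descriptors change only through CIP priority.
Conditions: Zn, CH2Br2, TiCl4 (Lombardo reagent, excess), THF–CH2Cl2, 0 °C to rt
Reagents that add atoms: dibromomethane, BrCBr
Why: Lombardo methylenation is non-basic, so it tolerates the free OH groups and the acetate, avoids retro-aldol and C1 epimerisation of the β-hydroxy ketone, and locks the cis C1/C5 relationship.

**Step 6**
Reactants: 9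
Product: 10, 3-hydroxy-2-[(1R,2S,3S,4S,7S)-3-(hydroxymethyl)-8,8-dimethylspiro[bicyclo[5.1.0]octane-4,2'-oxiran]-2-yl]propyl acetate
Conditions: VO(acac)2 (5 mol %), t-BuOOH (decane), CH2Cl2, 0 °C
Reagents that add atoms: tert-butyl hydroperoxide, CC(C)(C)OO
Why: In this vanadium-catalysed homoallylic-OH-directed epoxidation of the only alkene present, the C2-OH delivers oxygen to the face bearing C2, which is also the face anti to CMe2, so that O is cis to C2 and C14 is cis to H1 (sets C10).

**Step 7 (one pot)**
Reactants: 10
Product: 12, plagiochilin A, via the non-isolated dialdehyde 11, 2-[(1R,2S,3R,4S,7S)-3-formyl-8,8-dimethylspiro[bicyclo[5.1.0]octane-4,2'-oxiran]-2-yl]-3-oxopropyl acetate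
Conditions: (COCl)2, DMSO, CH2Cl2, −78 °C; i-Pr2NEt, to −30 °C; then Ac2O, DMAP, to 0 °C
Reagents that add atoms: acetic anhydride, CC(=O)OC(C)=O
Why: Swern double oxidation activates both OH groups before base is added, so no lactol or lactone forms; the more acidic C4–H aldehyde then enolises and its oxygen closes on the C2 aldehyde in an iridoid-type enol-lactol formation, any acetate lost by E1cB can re-add to reach the same enolate, the C4 stereocentre disappears, and acylation of the equatorial lactol places OAc trans to the C1–C10 bond (sets C2).

## Compound list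

| No. | Name | SMILES | Role |
|---|---|---|---|
| 1 | cyclohepta-1,3-diene | C1=CC=CCCC1 | starting material |
| 2 | 2,2-dichloropropane | CC(C)(Cl)Cl | starting material |
| 3 | (1R,7S)-8,8-dimethylbicyclo[5.1.0]oct-2-ene | C1CC[C@H]2[C@@H](C=C1)C2(C)C | intermediate |
| 4 | (1R,7S)-8,8-dimethylbicyclo[5.1.0]oct-2-en-4-one | O=C1CC[C@H]2[C@@H](C=C1)C2(C)C | intermediate |
| 5 | formaldehyde | C=O | starting material |
| 6 | (1R,7S)-3-(hydroxymethyl)-8,8-dimethylbicyclo[5.1.0]oct-2-en-4-one | O=C1CC[C@H]2[C@@H](C=C1CO)C2(C)C | intermediate |
| 7 | (±)-glycidyl acetate | CC(=O)OCC1CO1 | starting material |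
| 8 | keto diol monoacetate (C4 epimers) | O=C1CC[C@H]2[C@@H]([C@@H](C(CO)COC(C)=O)[C@H]1CO)C2(C)C | intermediate |
| 9 | methylidene diol monoacetate (C4 epimers) | C=C1CC[C@H]2[C@@H]([C@@H](C(CO)COC(C)=O)[C@H]1CO)C2(C)C | intermediate |
| 10 | spiro-epoxy diol monoacetate (C4 epimers) | C1O[C@]12CC[C@H]3[C@@H]([C@@H](C(CO)COC(C)=O)[C@H]2CO)C3(C)C | intermediate |
| 11 | epoxy dialdehyde (C4 epimers) | C1O[C@]12CC[C@H]3[C@@H]([C@@H](C(C=O)COC(C)=O)[C@H]2C=O)C3(C)C | intermediate (not isolated) |
| 12 | plagiochilin A | CC(=O)OCC1=CO[C@H](OC(C)=O)[C@@H]2[C@H]1[C@@H]1[C@H](CC[C@@]23CO3)C1(C)C | target |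

## Step count and main risks

Total steps: 7. Longest linear sequence: 7.

Steps most likely to fail:

1. **Step 4.**
   - Risks: the intermolecular addition to a hindered enone may be slow. Ti(III) may reduce the radical or the enone instead. The enolate may lose the β-OH. The endo-methyl may steer protonation to the wrong face and give trans C1/C5.
   - Fallback: let a ring enforce the cis fusion. Couple enone 4 with 3,4-epoxybutanal under Ti(III) in a Giese–aldol [3+2] annulation to a cis-hydroazulenol. After methylenation and epoxidation, dehydrate to the C2=C3 cyclopentene and cleave it by ozonolysis to the same dialdehyde.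
2. **Step 7.**
   - Risks: the β,γ-epoxy aldehyde may open by E1cB, and the β-acetoxy aldehyde may eliminate.
3. **Step 1.**
   - Risk: enantioselectivity on this cyclic diene is untested.
   - Fallback: use a desymmetrisation route. Dimethylcyclopropanate cyclohept-4-enone (8 heavy atoms) to meso 8,8-dimethylbicyclo[5.1.0]octan-4-one. Deprotonate enantioselectively with a chiral lithium amide and TMSCl, then carry out Saegusa oxidation to 4. This also removes the allylic oxidation of Step 2.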